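The earlier runs and the new flask stem from a simulated flask from invented constants; scatter was added.

| flask | starting material | protic impurity | temperature | remark | time |
|---|---|---|---|---|---|
| gamma | 46 mM | 3.3 mM | 60 °C | run made earlier |  |
| theta | 73 mM | 3.3 mM | 80 °C | run made earlier |  |
| delta | 33 mM | 4.9 mM | 60 °C | run made earlier |  |
| Monday's | 33 mM | 3.30 mM | 65 °C |  | 80 min |
| Saturday's | 33 mM | 3.30 mM | 80 °C |  | 80 min |
| Sunday's | 33 mM | 3.30 mM |  | at 95 °C until 15 min, from then on at 65 °C | 80 min |
| Tuesday's | 33 mM | 3.30 mM | 95 °C |  | 80 min |

| run | time / min | target / % |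
|---|---|---|
| gamma | 12.0 | 3.3 |
| gamma | 25.0 | 6.7 |
| gamma | 40.0 | 11.1 |
| gamma | 50.0 | 13.2 |
| theta | 6.00 | 12.2 |
| theta | 12.0 | 20.9 |
| theta | 20.0 | 32.7 |
| theta | 25.0 | 35.0 |
| delta | 12.0 | 3.5 |
| delta | 25.0 | 6.4 |
| delta | 40.0 | 10.5 |
| delta | 50.0 | 12.1 |

(standard deviation of a reading: 1 percentage point)

- what was read earlier has a scatter of 1 percentage point, one standard deviation
- in a conversion other conformer counts as not yet reacted

* the best flask by amount of target, in percent of the starting material charged; "all alike" if 1.5 percentage points covers them all (Monday's / Saturday's / Sunday's / Tuesday's / all alike)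
* amount of target at the end, in percent of the starting material charged, Monday's
* amount of target at the end, in percent of the starting material charged, Saturday's
* amount of target at the end, in percent of the starting material charged, Sunday's
* amount of target at the end, in percent of the starting material charged, Tuesday's

- Sunday's flask spends 15 min at 95 °C and the rest at 65 °C, while Saturday's flask sits at 80 °C throughout; so ask how far each has aged on one common clock.
- Treat each early reading as a first-order rate constant, the inverse of a time constant: k = ln(1/(1 − y))/t, where y is the fraction turned into target by time t.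
- Gamma's last reading gives k = 0.00283 min⁻¹ at 60 °C, and theta's first gives 0.0217 min⁻¹ at 80 °C. The charges differ, but gamma and delta read 13.2 % and 12.1 % at 50.0 min, although charge and impurity both moved between them, so I compare percentages.
- Divide one k by the other and time drops out: the ratio is 7.67, which reads as an activation energy E = 99.6 kJ mol⁻¹, with the scatter of the readings in it.
- Let s be the speed of a temperature, the minutes at 80 °C that one minute there is worth: 3.98 at 95 °C and 0.222 at 65 °C. A flask's age θ is the sum of s times its minutes.
- My reckoning: Sunday's θ is 74.2 min, against 80 min for Saturday's, so Sunday's stands slightly behind and should end close to Saturday's. Tuesday's θ is 319 min, far beyond anything read. The clock gives positions, not yields, and theta stops at 25.0 min.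
- The forecast gave Monday's 28 %, Saturday's 53 %, Sunday's 50 % and Tuesday's 35 %, the last with a range of 8 % to 65 %: “Saturday and Sunday are close; I lean towards Saturday.”
- The flasks give Monday's 28.9 %, Saturday's 62.7 %, Sunday's 62.2 % and Tuesday's 71.8 %, so Tuesday's is best.

    starting material → target (k = 1.30 h⁻¹, Ea = 100 kJ mol⁻¹)
    other conformer ⇌ dormant form (K = 2.60, k = 0.160 h⁻¹, Ea = 105 kJ mol⁻¹, ΔH = −45.0 kJ mol⁻¹)
    starting material ⇌ other conformer (K = 1.70, k = 0.410 h⁻¹, Ea = 107 kJ mol⁻¹, ΔH = −30.0 kJ mol⁻¹)
    other conformer → isomer of the product (k = 0.880 h⁻¹, Ea = 99.0 kJ mol⁻¹)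
    starting material + target → side product (k = 6.60 M⁻¹ h⁻¹, Ea = 86.0 kJ mol⁻¹)
    starting material + protic impurity → quenched substrate (k = 17.0 M⁻¹ h⁻¹, Ea = 66.0 kJ mol⁻¹)
    (constants at 80 °C)

- Saturday's and Sunday's differ by 0.50 percentage points, inside 1.5 points; Sunday's 65.0 min at 65 °C counted for 14.4 min. The steps to target, to other conformer and to isomer of the product have barriers of 100 kJ mol⁻¹, 107 kJ mol⁻¹ and 99.0 kJ mol⁻¹, of like size, which is what lets these steps share one clock. Tuesday's minus Monday's is 43 points, and −17 points without what the temperature does to the turning of starting material into target, the largest single effect on that gap.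
- Now leave Monday's flask until 3.0 h: θ is 40.0 min, which points to Saturday's at 40.0 min, with target 48.6 % and starting material 30.4 %. The computed flask holds target 47.9 % and starting material 30.3 %.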